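**Retrosynthetic overview**
1. The 10,11-oxirane is made last, by reagent-controlled epoxidation of the prenyl alkene of a tris-angelate diol.
2. That diol comes from a 1,2,3-triol by O2-selective angeloylation. The triol comes from an all-cis allylic 1,2-diol by the key C–O step: hydroxyl-directed anti addition of OH (C3) and angelate (C4) across C3=C4 through a transient 3,4-oxirane.
3. The cis-diol comes from a carvone-type enone by α′-hydroxylation (C1–O), inversion at C1 and 1,2-reduction of the C2 ketone.
4. The enone side chain comes from the isopropenyl group of (S)-carvone: allylic chlorination, oxidation to the enal, catalytic asymmetric allylation (C8), cross-metathesis (prenyl), angeloylation.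
5. Ring order: the cyclohexane is taken intact from carvone; the 3,4-oxirane is formed and opened in step 9; the 10,11-oxirane is closed in step 11.

Assumption: locants follow the bisabolane skeleton (ring C1–C6, CH3-15 on C3, side chain C7(=C14)–C8–C9–C10–C11(C12)(C13) on C6). Angelate/Ang = (Z)-2-methylbut-2-enoate. "Up/down" refer to the ring drawn with C1→C6 clockwise and the C6 side chain down; the target then has 1-OH, 2-OAng and 3-OH down and 3-CH3 and 4-OAng up.

**Step 1**
Reactants: 1 (S)-(+)-carvone
Product: 2 (5S)-5-(3-chloroprop-1-en-2-yl)-2-methylcyclohex-2-en-1-one (10-chlorocarvone)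
Conditions: Ca(OCl)2, CO2 (dry ice), CH2Cl2/H2O, 0 °C
Reagents that add atoms: calcium hypochlorite Ca(OCl)2, [Ca+2].[O-]Cl.[O-]Cl
Why: Ene-type allylic chlorination by HOCl made in situ attacks only the electron-rich 1,1-disubstituted alkene (the enone alkene is deactivated) and returns the double bond to the isopropenyl position, as established on carvone itself, without touching the stereocenter.

**Step 2**
Reactants: 2 10-chlorocarvone
Product: 3 2-[(1S)-4-methyl-5-oxocyclohex-3-en-1-yl]prop-2-enal
Conditions: NMO (4 equiv), KI (0.2 equiv), MeCN, 4 Å MS, rt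
Reagents that add atoms: N-methylmorpholine N-oxide, C[N+]1([O-])CCOCC1
Why: Ganem-type N-oxide oxidation (Kornblum family): the allylic halide O-alkylates the N-oxide and the alkoxyammonium salt collapses to the 2-substituted acrolein under near-neutral conditions that leave C6 untouched.

**Step 3**
Reactants: 3 enal; 4 allylboronic acid pinacol ester
Product: 5 (5S)-5-[(3S)-3-hydroxyhexa-1,5-dien-2-yl]-2-methylcyclohex-2-en-1-one
Conditions: 4 (1.3 equiv), (S)-TRIP phosphoric acid (5 mol %), toluene, 4 Å MS, −30 °C
Reagents that add atoms: allylboronic acid pinacol ester 4, C=CCB1OC(C)(C)C(C)(C)O1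
Why: Chiral phosphoric acid-catalysed allylboration of the aldehyde (the ring ketone is inert) through a closed chair transition state in which (S)-TRIP, the antipode of the catalyst that gives (R)-carbinols from benzaldehyde, exposes the Si face of the formyl group and sets C8 as S under catalyst control.

**Step 4**
Reactants: 5 homoallylic alcohol; 6 2-methylbut-2-ene
Product: 7 (6S,8S)-8-hydroxybisabola-3,7(14),10-trien-2-one
Conditions: 6 (30 equiv), second-generation Grubbs catalyst RuCl2(=CHPh)(PCy3)(H2IMes) (5 mol %), CH2Cl2, 40 °C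
Reagents that add atoms: 2-methylbut-2-ene 6, CC=C(C)C
Why: Olefin cross-metathesis converts the monosubstituted alkene into the prenyl group, while the 1,1-disubstituted C7=C14 alkene and the enone are too hindered or electron-poor to take part, and no stereocenter is affected.

**Step 5**
Reactants: 7 allylic alcohol; 8 angelic acid
Product: 9 (6S,8S)-8-angeloyloxybisabola-3,7(14),10-trien-2-one
Conditions: 8 (2 equiv), 2,4,6-Cl3C6H2COCl (2 equiv), Et3N (2.2 equiv), toluene, rt; then 7, 75 °C (no DMAP)
Reagents that add atoms: angelic acid 8, C/C=C(/C)C(=O)O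
Why: Yamaguchi-type esterification through the mixed 2,4,6-trichlorobenzoic anhydride acylates O8 with retention at C8, and leaving out nucleophilic catalysts avoids Z-to-E isomerisation of the angelate.

**Step 6**
Reactants: 9 enone angelate
Product: 11 (1R,6R,8S)-8-angeloyloxy-1-hydroxybisabola-3,7(14),10-trien-2-one, via potassium dienolate 10 (not isolated)
Conditions: KN(SiMe3)2 (1.1 equiv), THF, −78 °C; then 2-(phenylsulfonyl)-3-phenyloxaziridine (1.5 equiv), −78 °C; aq. NH4Cl
Reagents that add atoms: 2-(phenylsulfonyl)-3-phenyloxaziridine, O=S(=O)(c1ccccc1)N1OC1c1ccccc1; KN(SiMe3)2, C[Si](C)(C)[N-][Si](C)(C)C.[K+] (potassium stays only in 10)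
Why: Kinetic α′-deprotonation gives the cross-conjugated dienolate (the ester is far less acidic), and Davis oxaziridine hydroxylation delivers oxygen to the face anti to the C6 side chain, giving the trans 1-hydroxy ketone (1R) that is inverted in step 7.

**Step 7**
Reactants: 11 trans α′-hydroxy ketone
Product: 12 (1S,6R,8S)-8-angeloyloxy-1-formyloxybisabola-3,7(14),10-trien-2-one
Conditions: HCO2H (3 equiv), PPh3 (3 equiv), DIAD (3 equiv), THF, 0 °C → rt
Reagents that add atoms: formic acid, OC=O
Why: Mitsunobu reaction: SN2 displacement of the oxyphosphonium group at the carbonyl-activated C1 by formate inverts C1 to S and places the C1 oxygen cis to the C6 side chain.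

**Step 8**
Reactants: 12 cis α′-formyloxy ketone
Product: 14 (1S,2R,6R,8S)-8-angeloyloxybisabola-3,7(14),10-triene-1,2-diol, via hydroxy formate 13 (not isolated)
Conditions: NaBH4 (1.1 equiv), CeCl3·7H2O (1.1 equiv), MeOH, −40 °C; then K2CO3 (0.3 equiv), 0 °C, 20 min
Reagents that add atoms: none
Why: Luche 1,2-reduction: hydride attacks C2 from the top face, anti to the pseudoaxial C1–O bond (the same sense as carvone to cis-carveol), giving the all-cis 2R alcohol, and the labile formate is then removed by catalytic methanolysis that leaves the angelate intact.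

**Step 9**
Reactants: 14 cis-diol; 8 angelic acid
Product: 16 (1S,2S,3S,4S,6R,8S)-4,8-bis(angeloyloxy)bisabola-7(14),10-diene-1,2,3-triol, via epoxy diol 15 (not isolated)
Conditions: VO(acac)2 (3 mol %), t-BuOOH (1.1 equiv, decane), CH2Cl2, 4 Å MS, 0 °C → rt; then Ti(OiPr)4 (1.5 equiv), 8 (3 equiv), rt → 35 °C; aq. tartaric acid
Reagents that add atoms: tert-butyl hydroperoxide, CC(C)(C)OO; angelic acid 8, C/C=C(/C)C(=O)O
Why: Proposed new method: a one-flask vanadium-to-titanium relay "directed anti-hydroxy-acyloxylation", in which the vanadyl tert-butylperoxo complex bound to the C2 alkoxide (reinforced by O1–H) transfers oxygen to the bottom face of C3=C4 to give 15, after which Ti(OiPr)4 forms a titanate with the C1/C2 diol that activates the oxirane and passes a titanium-bound angelate to the less substituted C4 from the top face in a trans-diaxial (Fürst–Plattner) SN2 opening that leads directly to the chair with the side chain equatorial, so that C3–OH ends down and C4–OAng up; the closest known reaction types are the VO(acac)2/t-BuOOH epoxidation of allylic alcohols and the Ti(OiPr)4-mediated C3-selective opening of 2,3-epoxy alcohols by carboxylic acids, which have not been merged in one flask, applied to a cyclic trisubstituted epoxy cis-diol or run with angelic acid.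

**Step 10**
Reactants: 16 triol; 8 angelic acid
Product: 18 (1S,2S,3R,4S,6R,8S)-2,4,8-tris(angeloyloxy)bisabola-7(14),10-diene-1,3-diol, via stannylene acetal 17 (not isolated)
Conditions: Bu2SnO (1.05 equiv), toluene, reflux (Dean–Stark), 2 h; then mixed anhydride from 8 (1.3 equiv), 2,4,6-Cl3C6H2COCl (1.3 equiv), Et3N (1.4 equiv), toluene, 0 → 40 °C
Reagents that add atoms: angelic acid 8, C/C=C(/C)C(=O)O; dibutyltin oxide Bu2SnO, CCCC[Sn](=O)CCCC (tin stays only in 17)
Why: Regioselective acylation through a dibutylstannylene acetal: in the five-membered tin acetal of the cis C1(axial)/C2(equatorial) diol the equatorial O2 is the nucleophilic oxygen and the tertiary O3–H is inert, so the angeloyl group is delivered to O2 with retention and without base-induced isomerisation.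

**Step 11**
Reactants: 18 tris-angelate diol
Product: 19 target, (1S,2S,3R,4S,6R,8S,10S)-2,4,8-tris(angeloyloxy)-10,11-epoxybisabol-7(14)-ene-1,3-diol
Conditions: L-fructose-derived Shi ketone (0.3 equiv), Oxone (2KHSO5·KHSO4·K2SO4, 1.5 equiv), K2CO3, Bu4NHSO4 (cat.), MeCN/CH2(OMe)2/aq. Na2B4O7–Na2EDTA buffer (pH ≈ 10), −10 → 0 °C
Reagents that add atoms: potassium peroxymonosulfate KHSO5 (active part of Oxone), [K+].[O-]S(=O)(=O)OO
Why: Shi asymmetric epoxidation: the chiral dioxirane attacks only the electron-rich trisubstituted C10=C11 alkene (C7=C14 is 1,1-disubstituted and deactivated by the allylic ester, the angelate alkenes are electron-poor) through the spiro transition state that gives 10S, the mirror image of the 10R sense of the D-fructose-derived ketone; low temperature and short time limit O2→O1 acyl migration.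

**Compound list**
1 | (S)-(+)-carvone, (5S)-2-methyl-5-(prop-1-en-2-yl)cyclohex-2-en-1-one | C=C(C)[C@H]1CC=C(C)C(=O)C1 | starting material
2 | (5S)-5-(3-chloroprop-1-en-2-yl)-2-methylcyclohex-2-en-1-one (10-chlorocarvone) | C=C(CCl)[C@H]1CC=C(C)C(=O)C1 | intermediate
3 | 2-[(1S)-4-methyl-5-oxocyclohex-3-en-1-yl]prop-2-enal | C=C(C=O)[C@H]1CC=C(C)C(=O)C1 | intermediate
4 | allylboronic acid pinacol ester | C=CCB1OC(C)(C)C(C)(C)O1 | starting material
5 | (5S)-5-[(3S)-3-hydroxyhexa-1,5-dien-2-yl]-2-methylcyclohex-2-en-1-one | C=C([C@H](CC=C)O)[C@H]1CC=C(C)C(=O)C1 | intermediate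
6 | 2-methylbut-2-ene | CC=C(C)C | starting material
7 | (6S,8S)-8-hydroxybisabola-3,7(14),10-trien-2-one | C=C([C@H](CC=C(C)C)O)[C@H]1CC=C(C)C(=O)C1 | intermediate
8 | angelic acid, (Z)-2-methylbut-2-enoic acid | C/C=C(/C)C(=O)O | starting material
9 | (6S,8S)-8-angeloyloxybisabola-3,7(14),10-trien-2-one | C=C([C@H](CC=C(C)C)OC(=O)/C(C)=C\C)[C@H]1CC=C(C)C(=O)C1 | intermediate
10 | potassium C1=C2 dienolate of 9 (O–K on C2) | C=C([C@H](CC=C(C)C)OC(=O)/C(C)=C\C)[C@H]1CC=C(C)C([O-])=C1.[K+] | intermediate (not isolated)
11 | (1R,6R,8S)-8-angeloyloxy-1-hydroxybisabola-3,7(14),10-trien-2-one (1-OH trans to the side chain) | C=C([C@H](CC=C(C)C)OC(=O)/C(C)=C\C)[C@H]1CC=C(C)C(=O)[C@@H]1O | intermediate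
12 | (1S,6R,8S)-8-angeloyloxy-1-formyloxybisabola-3,7(14),10-trien-2-one (1-O cis to the side chain) | C=C([C@H](CC=C(C)C)OC(=O)/C(C)=C\C)[C@H]1CC=C(C)C(=O)[C@H]1OC=O | intermediate
13 | (1S,2R,6R,8S)-8-angeloyloxy-1-formyloxybisabola-3,7(14),10-trien-2-ol | C=C([C@H](CC=C(C)C)OC(=O)/C(C)=C\C)[C@H]1CC=C(C)[C@@H](O)[C@H]1OC=O | intermediate (not isolated)
14 | (1S,2R,6R,8S)-8-angeloyloxybisabola-3,7(14),10-triene-1,2-diol (side chain, 1-OH and 2-OH all cis) | C=C([C@H](CC=C(C)C)OC(=O)/C(C)=C\C)[C@H]1CC=C(C)[C@@H](O)[C@H]1O | intermediate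
15 | (1S,2S,3S,4R,6R,8S)-8-angeloyloxy-3,4-epoxybisabola-7(14),10-diene-1,2-diol (oxirane cis to both hydroxyls) | C=C([C@H](CC=C(C)C)OC(=O)/C(C)=C\C)[C@H]1C[C@H]2O[C@@]2(C)[C@@H](O)[C@H]1O | intermediate (not isolated)
16 | (1S,2S,3S,4S,6R,8S)-4,8-bis(angeloyloxy)bisabola-7(14),10-diene-1,2,3-triol | C=C([C@H](CC=C(C)C)OC(=O)/C(C)=C\C)[C@H]1C[C@H](OC(=O)/C(C)=C\C)[C@@](C)(O)[C@@H](O)[C@H]1O | intermediate
17 | 1,2-O-dibutylstannylene acetal of 16 | C=C([C@H](CC=C(C)C)OC(=O)/C(C)=C\C)[C@H]1C[C@H](OC(=O)/C(C)=C\C)[C@@](C)(O)[C@@H](O2)[C@H]1O[Sn]2(CCCC)CCCC | intermediate (not isolated)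
18 | (1S,2S,3R,4S,6R,8S)-2,4,8-tris(angeloyloxy)bisabola-7(14),10-diene-1,3-diol | C=C([C@H](CC=C(C)C)OC(=O)/C(C)=C\C)[C@H]1C[C@H](OC(=O)/C(C)=C\C)[C@@](C)(O)[C@@H](OC(=O)/C(C)=C\C)[C@H]1O | intermediate
19 | (1S,2S,3R,4S,6R,8S,10S)-2,4,8-tris(angeloyloxy)-10,11-epoxybisabol-7(14)-ene-1,3-diol (CNP0421750.2) | C=C([C@H](C[C@@H]1OC1(C)C)OC(=O)/C(C)=C\C)[C@H]1C[C@H](OC(=O)/C(C)=C\C)[C@@](C)(O)[C@@H](OC(=O)/C(C)=C\C)[C@H]1O | target

**Step count and risks**
Total: 11 steps, all in one line from 1. Longest linear sequence: 11 steps. No protecting group is used apart from the formate that is carried for one step.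

The three steps most likely to fail:

Step 9 (the proposed relay). Residual peroxide or vanadium may interfere with the titanium stage, or the titanate of the cis-diol may open the oxirane sluggishly. The fallback sets out from 14 and separates the two events into known reactions. VO(acac)2/t-BuOOH epoxidation is run alone and epoxy diol 15 is isolated. Compound 15 is then opened at C4 without any Lewis acid, by SN2 attack of caesium angelate (8, Cs2CO3, DMF, 70 °C). The route is rejoined at 16. No compound outside the list is made (entry F0).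

Step 7 (Mitsunobu inversion at a hindered α-ketol). Elimination toward the dienone or retention through an acyloxyphosphonium path are possible. The fallback sets out from 11 and replaces the redox condensation by a sulfonate route. Tf2O/pyridine (CH2Cl2, −40 °C) gives the trans C1 triflate F1. This very reactive α-keto triflate is displaced with inversion by HCO2Cs/18-crown-6 in DMF at 0 °C. The route is rejoined at 12.

Step 10 (O2-selective acylation of the triol). A six-membered tin acetal across O1/O3 would send the acyl group to O1. The fallback sets out from 16 and uses temporary protection in place of tin activation. PhB(OH)2 in refluxing toluene ties the syn-diaxial O1 and O3 into the cyclic 1,3-O-phenylboronate F2, which leaves only the equatorial O2–H free. Yamaguchi angeloylation as in step 5 gives the 2-O-angeloyl boronate F3. Transesterification with pinacol (CH2Cl2, rt) frees the diol. The route is rejoined at 18.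

**Further compounds**
F1 | step 7 | (1R,6R,8S)-8-angeloyloxy-1-(trifluoromethanesulfonyloxy)bisabola-3,7(14),10-trien-2-one | C=C([C@H](CC=C(C)C)OC(=O)/C(C)=C\C)[C@H]1CC=C(C)C(=O)[C@@H]1OS(=O)(=O)C(F)(F)F
F0 | step 9 | none | none
F2 | step 10 | 1,3-O-phenylboronate of triol 16 | C=C([C@H](CC=C(C)C)OC(=O)/C(C)=C\C)[C@H]1C[C@H](OC(=O)/C(C)=C\C)[C@@](C)(O2)[C@@H](O)[C@H]1OB2c1ccccc1
F3 | step 10 | 2-O-angeloyl 1,3-O-phenylboronate (boronate of 18) | C=C([C@H](CC=C(C)C)OC(=O)/C(C)=C\C)[C@H]1C[C@H](OC(=O)/C(C)=C\C)[C@@](C)(O2)[C@@H](OC(=O)/C(C)=C\C)[C@H]1OB2c1ccccc1
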